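**Plan**

Labdane numbering: ring A = C1–C5 and C10 (OH on C2; methyl C18 and carboxyl C19 on C4); ring B = C5–C10 (C8=C17H2, side chain C11–C16 on C9, methyl C20 on C10).
Cuts: C13=C14 with C14–C15 (alkyne carboalumination–acylation); C9–C11 with C8=C17 (organocerium addition to a C9 ketone, then allylic reduction); C2–C3 together with C4–C18 (one reductive event); C10–C1 and C5–C4 on 2-methylcyclohex-2-enone.
Enabling feature: the C2 hydroxyl is γ to the C19 carboxyl (O–C2–C3–C4–C19). An aldehyde ketyl at C2 can therefore add to C3, the CH2 end of an acrylate whose α-carbon C4 sits on C5, and the enolate left at C4 takes the methyl group; the axial C10 methyl of the new chair controls both C2 and C4.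
Forward: ring B (a cyclohexanone) first, ring A by the ketyl–acrylate closure, then C8 and C9 on the rigid trans-decalin, side-chain terminus last.
Stereochemistry: C5 by copper-catalysed asymmetric conjugate addition; C10 by enolate allylation anti to the C5 group; C2 and C4 relayed from C10 in the key step; C9 by α-face addition to the C9 ketone and palladium hydride delivery to the same face; the E enoate by syn carboalumination.

Key step: step 5

Remark: the ligand antipode named in step 1 is assumed to give the 3S adduct; if the sense proves opposite, its enantiomer is used.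

**Route**

Step 1
Reactants: 1 2-methylcyclohex-2-en-1-one; 2 isopropenylmagnesium bromide; 3 allyl iodide
Product: 5 (2S,3S)-2-methyl-2-(prop-2-en-1-yl)-3-(prop-1-en-2-yl)cyclohexan-1-one, via magnesium enolate 4 (not isolated)
Conditions: Cu(OTf)2 (4 mol%), (S)-3-(1-hydroxy-4-methylpentan-2-yl)-1-(2,4,6-trimethylphenyl)-4,5-dihydro-1H-imidazol-3-ium hexafluorophosphate (5 mol%), Et2O, −30 °C; then 3, DMPU, 0 → 23 °C
Reagents that add atoms: none
Why: Copper-catalysed asymmetric conjugate addition of a Grignard reagent to an α-substituted cyclic enone with enolate trapping: the carbene–copper catalyst fixes the isopropenyl-bearing carbon (C5), and allyl iodide alkylates magnesium enolate 4 on the face anti to that group, so the quaternary C10 carries its methyl cis and its allyl trans to the isopropenyl group.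

Step 2
Reactants: 5 (2S,3S)-2-methyl-2-(prop-2-en-1-yl)-3-(prop-1-en-2-yl)cyclohexan-1-one
Product: 6 (2S,3S)-3-(3-hydroxyprop-1-en-2-yl)-2-methyl-2-(prop-2-en-1-yl)cyclohexan-1-one
Conditions: SeO2 (0.3 equiv), t-BuOOH (3 equiv), CH2Cl2, 0 → 23 °C
Reagents that add atoms: tert-butyl hydroperoxide, CC(C)(C)OO
Why: Selenium dioxide allylic hydroxylation (ene reaction followed by [2,3]-sigmatropic shift) should take place at the methyl group of the more nucleophilic 1,1-disubstituted isopropenyl alkene rather than at the monosubstituted allyl group or the hindered ring methine, and it creates no stereocentre.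

Step 3
Reactants: 6 (2S,3S)-3-(3-hydroxyprop-1-en-2-yl)-2-methyl-2-(prop-2-en-1-yl)cyclohexan-1-one
Product: 8 2-(trimethylsilyl)ethyl 2-[(1R,2S)-2-methyl-3-oxo-2-(prop-2-en-1-yl)cyclohexyl]prop-2-enoate, via enal 7 (not isolated)
Conditions: MnO2 (15 equiv), 1,4-dimethyl-4H-1,2,4-triazol-1-ium iodide (10 mol%), DBU (1.1 equiv), Me3SiCH2CH2OH (5 equiv), CH2Cl2, 23 °C
Reagents that add atoms: 2-(trimethylsilyl)ethanol, C[Si](C)(C)CCO
Why: NHC-catalysed oxidative esterification: MnO2 oxidises the allylic alcohol to enal 7, whose carbene adduct is oxidised again to an acyl azolium that the silyl alcohol intercepts, so the acrylate (C3=C4–C19) is made without strong base and without touching the ketone or the allyl group.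

Step 4
Reactants: 8 2-(trimethylsilyl)ethyl 2-[(1R,2S)-2-methyl-3-oxo-2-(prop-2-en-1-yl)cyclohexyl]prop-2-enoate
Product: 10 2-(trimethylsilyl)ethyl 2-[(1R,2S)-2-methyl-3-oxo-2-(2-oxoethyl)cyclohexyl]prop-2-enoate, via ozonide 9 (not isolated)
Conditions: O3, CH2Cl2, −78 °C (Sudan Red 7B end point); then PPh3, −78 → 23 °C
Reagents that add atoms: ozone, [O-][O+]=O
Why: Ozonolysis with reductive work-up: ozone should cleave the electron-rich terminal alkene of the allyl group well before the electron-poor acrylate alkene, which unmasks the C2 aldehyde on the carbon next to the quaternary C10.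

Step 5
Reactants: 10 2-(trimethylsilyl)ethyl 2-[(1R,2S)-2-methyl-3-oxo-2-(2-oxoethyl)cyclohexyl]prop-2-enoate
Product: 12 2-(trimethylsilyl)ethyl (1S,3R,4aS,8aR)-3-hydroxy-1,4a-dimethyl-5-oxodecahydronaphthalene-1-carboxylate, via samarium ester enolate 11 (not isolated)
Conditions: 10 added over 30 min to SmI2 (2.2 equiv), HMPA (10 equiv), THF, −78 °C; then MeI (10 equiv), −78 → −30 °C; aq. NH4Cl
Reagents that add atoms: iodomethane, CI
Why: Proposed new method: SmI2 reduces the aldehyde of 10 to a ketyl radical anion at C2, which adds to C3, the unsubstituted terminus of the acrylate, and closes ring A in the 6-endo-trig mode (5-exo attack at the substituted α-carbon C4 is disfavoured by polarity and substitution); the α-ester radical at C4 takes a second electron to give the trivalent samarium ester enolate 11, which is C-methylated by iodomethane. The closest known reaction types are the SmI2 ketyl–olefin cyclisation of aldehydes onto acrylates, with protonation or aldol capture of the samarium enolate, and the methylation of lithium enolates of C4 esters in trans-decalins; joining the two in one flask is the new element. At C2 the bulky O–Sm group should sit equatorial (α) in the chair transition state leading to the trans-decalin, away from the axial C10 methyl, which gives the 2α alcohol. At C4 the exocyclic enolate is shielded on its β face by the 1,3-diaxial C10 methyl, so iodomethane should enter from the α (equatorial) side and leave the ester axial (β). The step needs reduction of the aldehyde in the presence of the C9 ketone, which the much faster electron transfer to an aldehyde and the hindrance of a ketone next to a quaternary carbon should secure, and C- over O-alkylation, which the soft electrophile and HMPA favour.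

Step 6
Reactants: 12 2-(trimethylsilyl)ethyl (1S,3R,4aS,8aR)-3-hydroxy-1,4a-dimethyl-5-oxodecahydronaphthalene-1-carboxylate
Product: 13 2-(trimethylsilyl)ethyl (1S,3R,4aS,8aR)-3-[(tert-butyldimethylsilyl)oxy]-1,4a-dimethyl-5-oxodecahydronaphthalene-1-carboxylate
Conditions: TBSCl, imidazole, DMF, 23 °C
Reagents that add atoms: tert-butyl(chloro)dimethylsilane, CC(C)(C)[Si](C)(C)Cl
Why: Standard silylation of the unhindered equatorial secondary alcohol, which shields it from the amide base, the organocerium reagent and the trimethylaluminium used later.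

Step 7
Reactants: 13 2-(trimethylsilyl)ethyl (1S,3R,4aS,8aR)-3-[(tert-butyldimethylsilyl)oxy]-1,4a-dimethyl-5-oxodecahydronaphthalene-1-carboxylate
Product: 17 2-(trimethylsilyl)ethyl (1S,3R,4aS,8aR)-3-[(tert-butyldimethylsilyl)oxy]-1,4a-dimethyl-6-methylidene-5-oxodecahydronaphthalene-1-carboxylate, via lithium enolate 14 (not isolated), via Mannich base 15 (not isolated), via ammonium iodide 16 (not isolated)
Conditions: lithium diisopropylamide, THF, −78 °C; CH2=NMe2+ I−, −78 → 23 °C; MeI, MeOH, 23 °C; DBU, CH2Cl2, 23 °C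
Reagents that add atoms: N,N-dimethylmethyleneiminium iodide, C=[N+](C)C.[I-]
Why: Mannich methylenation of a ketone (Eschenmoser methylenation): because C10 is quaternary the enolate can form only toward C8, the iminium salt aminomethylates it, and quaternisation followed by base-induced elimination gives the exocyclic enone, while the now quaternary C4 ester cannot enolise.

Step 8
Reactants: 17 2-(trimethylsilyl)ethyl (1S,3R,4aS,8aR)-3-[(tert-butyldimethylsilyl)oxy]-1,4a-dimethyl-6-methylidene-5-oxodecahydronaphthalene-1-carboxylate; 18 (4-bromobut-1-yn-1-yl)trimethylsilane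
Product: 22 2-(trimethylsilyl)ethyl (1S,3R,4aS,5S,8aR)-3-[(tert-butyldimethylsilyl)oxy]-5-[(methoxycarbonyl)oxy]-1,4a-dimethyl-6-methylidene-5-[4-(trimethylsilyl)but-3-yn-1-yl]decahydronaphthalene-1-carboxylate, via Grignard reagent 19 (not isolated), via organocerium reagent 20 (not isolated), via cerium alkoxide 21 (not isolated)
Conditions: 18, Mg, THF, 23 °C; CeCl3, THF, −78 °C; 17, −78 °C; then ClCO2Me, −78 → 0 °C
Reagents that add atoms: methyl chloroformate, COC(=O)Cl
Why: Organocerium 1,2-addition to a hindered enone followed by acylation of the alkoxide: the weakly basic cerium reagent should add to the C9 carbonyl rather than in the conjugate sense, from the α face opposite the axial C10 methyl (the usual course for ketones flanked by an angular methyl), which places the chain α and the carbonate oxygen β.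

Step 9
Reactants: 22 2-(trimethylsilyl)ethyl (1S,3R,4aS,5S,8aR)-3-[(tert-butyldimethylsilyl)oxy]-5-[(methoxycarbonyl)oxy]-1,4a-dimethyl-6-methylidene-5-[4-(trimethylsilyl)but-3-yn-1-yl]decahydronaphthalene-1-carboxylate
Product: 23 2-(trimethylsilyl)ethyl (1S,3R,4aR,5S,8aR)-3-[(tert-butyldimethylsilyl)oxy]-1,4a-dimethyl-6-methylidene-5-[4-(trimethylsilyl)but-3-yn-1-yl]decahydronaphthalene-1-carboxylate
Conditions: Pd(OAc)2 (5 mol%), PBu3 (20 mol%), HCO2NH4 (3 equiv), 1,4-dioxane, 100 °C
Reagents that add atoms: none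
Why: Palladium-catalysed formate reduction of an allylic carbonate (Tsuji reduction): ionisation gives a π-allylpalladium formate that loses CO2 and transfers hydride from palladium to the more substituted terminus C9 on the α face (anti to both the departing carbonate and the axial C10 methyl), so C9 should end with its hydrogen α and the chain β-equatorial while the alkene stays exocyclic at C8.

Step 10
Reactants: 23 2-(trimethylsilyl)ethyl (1S,3R,4aR,5S,8aR)-3-[(tert-butyldimethylsilyl)oxy]-1,4a-dimethyl-6-methylidene-5-[4-(trimethylsilyl)but-3-yn-1-yl]decahydronaphthalene-1-carboxylate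
Product: 24 2-(trimethylsilyl)ethyl (1S,3R,4aR,5S,8aR)-5-(but-3-yn-1-yl)-3-[(tert-butyldimethylsilyl)oxy]-1,4a-dimethyl-6-methylidenedecahydronaphthalene-1-carboxylate
Conditions: K2CO3 (0.5 equiv), MeOH, 23 °C
Reagents that add atoms: none
Why: Base-catalysed methanolysis of the alkynyl C–Si bond (protodesilylation) should free the terminal alkyne without affecting the silyl ether or the hindered quaternary ester.

Step 11
Reactants: 24 2-(trimethylsilyl)ethyl (1S,3R,4aR,5S,8aR)-5-(but-3-yn-1-yl)-3-[(tert-butyldimethylsilyl)oxy]-1,4a-dimethyl-6-methylidenedecahydronaphthalene-1-carboxylate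
Product: 26 2-(trimethylsilyl)ethyl (1S,3R,4aR,5S,8aR)-3-[(tert-butyldimethylsilyl)oxy]-5-[(3E)-5-methoxy-3-methyl-5-oxopent-3-en-1-yl]-1,4a-dimethyl-6-methylidenedecahydronaphthalene-1-carboxylate, via alkenylalane 25 (not isolated)
Conditions: Me3Al (3 equiv), Cp2ZrCl2 (0.3 equiv), CH2Cl2, 0 → 23 °C; then ClCO2Me, 0 → 23 °C
Reagents that add atoms: trimethylaluminium, C[Al](C)C; methyl chloroformate, COC(=O)Cl
Why: Negishi zirconium-catalysed carboalumination: methyl and aluminium add syn across the terminal alkyne with aluminium on the terminal carbon, and acylation of alkenylalane 25 by the chloroformate with retention should give the E trisubstituted enoate with C12 trans to the ester.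

Step 12
Reactants: 26 2-(trimethylsilyl)ethyl (1S,3R,4aR,5S,8aR)-3-[(tert-butyldimethylsilyl)oxy]-5-[(3E)-5-methoxy-3-methyl-5-oxopent-3-en-1-yl]-1,4a-dimethyl-6-methylidenedecahydronaphthalene-1-carboxylate
Product: 28 (1S,3R,4aR,5S,8aR)-5-[(3E)-4-carboxy-3-methylbut-3-en-1-yl]-3-hydroxy-1,4a-dimethyl-6-methylidenedecahydronaphthalene-1-carboxylic acid (hypoxyterpoid A), via hydroxy acid monoester 27 (not isolated)
Conditions: Bu4NF (4 equiv), THF, 23 °C; then LiOH, THF/MeOH/H2O, 40 °C; aq. HCl to pH 3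
Reagents that add atoms: lithium hydroxide, [Li+].[OH-]
Why: Fluoride removes the silyl ether and cleaves the 2-(trimethylsilyl)ethyl ester by β-elimination at silicon (insensitive to the hindrance at C4), and saponification of the unhindered conjugated methyl ester then frees the second acid without touching any stereocentre or the alkene geometry.

**Compound list**

1 | 2-methylcyclohex-2-en-1-one | CC1=CCCCC1=O | starting material
2 | isopropenylmagnesium bromide (prop-1-en-2-ylmagnesium bromide) | C=C(C)[Mg]Br | starting material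
3 | allyl iodide (3-iodoprop-1-ene) | C=CCI | starting material
4 | bromomagnesium (3S)-2-methyl-3-(prop-1-en-2-yl)cyclohex-1-en-1-olate (not isolated) | CC1=C(O[Mg]Br)CCC[C@H]1C(C)=C | intermediate
5 | (2S,3S)-2-methyl-2-(prop-2-en-1-yl)-3-(prop-1-en-2-yl)cyclohexan-1-one | O=C1CCC[C@@H](C(C)=C)[C@]1(C)CC=C | intermediate
6 | (2S,3S)-3-(3-hydroxyprop-1-en-2-yl)-2-methyl-2-(prop-2-en-1-yl)cyclohexan-1-one | O=C1CCC[C@@H](C(=C)CO)[C@]1(C)CC=C | intermediate
7 | 2-[(1S,2S)-2-methyl-3-oxo-2-(prop-2-en-1-yl)cyclohexyl]prop-2-enal (not isolated) | O=C1CCC[C@@H](C(=C)C=O)[C@]1(C)CC=C | intermediate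
8 | 2-(trimethylsilyl)ethyl 2-[(1R,2S)-2-methyl-3-oxo-2-(prop-2-en-1-yl)cyclohexyl]prop-2-enoate | O=C1CCC[C@@H](C(=C)C(=O)OCC[Si](C)(C)C)[C@]1(C)CC=C | intermediate
9 | 2-(trimethylsilyl)ethyl 2-[(1R,2S)-2-methyl-3-oxo-2-(1,2,4-trioxolan-3-ylmethyl)cyclohexyl]prop-2-enoate, ozonide, epimers at the trioxolane carbon (not isolated) | O=C1CCC[C@@H](C(=C)C(=O)OCC[Si](C)(C)C)[C@]1(C)CC2OCOO2 | intermediate
10 | 2-(trimethylsilyl)ethyl 2-[(1R,2S)-2-methyl-3-oxo-2-(2-oxoethyl)cyclohexyl]prop-2-enoate | O=C1CCC[C@@H](C(=C)C(=O)OCC[Si](C)(C)C)[C@]1(C)CC=O | intermediate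
11 | cyclised decalin as its bis(diiodosamarium) derivative: C2 alkoxide (2α) and exocyclic C4 ester enolate (not isolated) | O=C1CCC[C@@H]2[C@]1(C)C[C@@H](O[Sm](I)I)CC2=C(O[Sm](I)I)OCC[Si](C)(C)C | intermediate
12 | 2-(trimethylsilyl)ethyl (1S,3R,4aS,8aR)-3-hydroxy-1,4a-dimethyl-5-oxodecahydronaphthalene-1-carboxylate | O=C1CCC[C@@H]2[C@]1(C)C[C@@H](O)C[C@]2(C)C(=O)OCC[Si](C)(C)C | intermediate
13 | 2-(trimethylsilyl)ethyl (1S,3R,4aS,8aR)-3-[(tert-butyldimethylsilyl)oxy]-1,4a-dimethyl-5-oxodecahydronaphthalene-1-carboxylate | O=C1CCC[C@@H]2[C@]1(C)C[C@@H](O[Si](C)(C)C(C)(C)C)C[C@]2(C)C(=O)OCC[Si](C)(C)C | intermediate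
14 | lithium enolate of 13 (C9–OLi, C8=C9) (not isolated) | [Li]OC1=CCC[C@@H]2[C@]1(C)C[C@@H](O[Si](C)(C)C(C)(C)C)C[C@]2(C)C(=O)OCC[Si](C)(C)C | intermediate
15 | 2-(trimethylsilyl)ethyl (1S,3R,4aS,8aR)-3-[(tert-butyldimethylsilyl)oxy]-6-[(dimethylamino)methyl]-1,4a-dimethyl-5-oxodecahydronaphthalene-1-carboxylate, C6 epimers (not isolated) | O=C1C(CN(C)C)CC[C@@H]2[C@]1(C)C[C@@H](O[Si](C)(C)C(C)(C)C)C[C@]2(C)C(=O)OCC[Si](C)(C)C | intermediate
16 | N-methyl ammonium iodide of 15 (not isolated) | O=C1C(C[N+](C)(C)C)CC[C@@H]2[C@]1(C)C[C@@H](O[Si](C)(C)C(C)(C)C)C[C@]2(C)C(=O)OCC[Si](C)(C)C.[I-] | intermediate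
17 | 2-(trimethylsilyl)ethyl (1S,3R,4aS,8aR)-3-[(tert-butyldimethylsilyl)oxy]-1,4a-dimethyl-6-methylidene-5-oxodecahydronaphthalene-1-carboxylate | C=C1CC[C@@H]2[C@](C)(C[C@@H](O[Si](C)(C)C(C)(C)C)C[C@]2(C)C(=O)OCC[Si](C)(C)C)C1=O | intermediate
18 | (4-bromobut-1-yn-1-yl)trimethylsilane | C[Si](C)(C)C#CCCBr | starting material
19 | [4-(trimethylsilyl)but-3-yn-1-yl]magnesium bromide (not isolated) | C[Si](C)(C)C#CCC[Mg]Br | intermediate
20 | dichloro[4-(trimethylsilyl)but-3-yn-1-yl]cerium (not isolated) | C[Si](C)(C)C#CCC[Ce](Cl)Cl | intermediate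
21 | dichlorocerium alkoxide of the C9 tertiary allylic alcohol (chain α, oxygen β) (not isolated) | C=C1CC[C@@H]2[C@](C)(C[C@@H](O[Si](C)(C)C(C)(C)C)C[C@]2(C)C(=O)OCC[Si](C)(C)C)[C@]1(O[Ce](Cl)Cl)CCC#C[Si](C)(C)C | intermediate
22 | 2-(trimethylsilyl)ethyl (1S,3R,4aS,5S,8aR)-3-[(tert-butyldimethylsilyl)oxy]-5-[(methoxycarbonyl)oxy]-1,4a-dimethyl-6-methylidene-5-[4-(trimethylsilyl)but-3-yn-1-yl]decahydronaphthalene-1-carboxylate | C=C1CC[C@@H]2[C@](C)(C[C@@H](O[Si](C)(C)C(C)(C)C)C[C@]2(C)C(=O)OCC[Si](C)(C)C)[C@]1(OC(=O)OC)CCC#C[Si](C)(C)C | intermediate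
23 | 2-(trimethylsilyl)ethyl (1S,3R,4aR,5S,8aR)-3-[(tert-butyldimethylsilyl)oxy]-1,4a-dimethyl-6-methylidene-5-[4-(trimethylsilyl)but-3-yn-1-yl]decahydronaphthalene-1-carboxylate | C=C1CC[C@@H]2[C@](C)(C[C@@H](O[Si](C)(C)C(C)(C)C)C[C@]2(C)C(=O)OCC[Si](C)(C)C)[C@H]1CCC#C[Si](C)(C)C | intermediate
24 | 2-(trimethylsilyl)ethyl (1S,3R,4aR,5S,8aR)-5-(but-3-yn-1-yl)-3-[(tert-butyldimethylsilyl)oxy]-1,4a-dimethyl-6-methylidenedecahydronaphthalene-1-carboxylate | C=C1CC[C@@H]2[C@](C)(C[C@@H](O[Si](C)(C)C(C)(C)C)C[C@]2(C)C(=O)OCC[Si](C)(C)C)[C@H]1CCC#C | intermediate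
25 | 2-(trimethylsilyl)ethyl (1S,3R,4aR,5S,8aR)-3-[(tert-butyldimethylsilyl)oxy]-5-[(3E)-4-(dimethylalumanyl)-3-methylbut-3-en-1-yl]-1,4a-dimethyl-6-methylidenedecahydronaphthalene-1-carboxylate (not isolated) | C=C1CC[C@@H]2[C@](C)(C[C@@H](O[Si](C)(C)C(C)(C)C)C[C@]2(C)C(=O)OCC[Si](C)(C)C)[C@H]1CC/C(C)=C/[Al](C)C | intermediate
26 | 2-(trimethylsilyl)ethyl (1S,3R,4aR,5S,8aR)-3-[(tert-butyldimethylsilyl)oxy]-5-[(3E)-5-methoxy-3-methyl-5-oxopent-3-en-1-yl]-1,4a-dimethyl-6-methylidenedecahydronaphthalene-1-carboxylate | C=C1CC[C@@H]2[C@](C)(C[C@@H](O[Si](C)(C)C(C)(C)C)C[C@]2(C)C(=O)OCC[Si](C)(C)C)[C@H]1CC/C(C)=C/C(=O)OC | intermediate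
27 | (1S,3R,4aR,5S,8aR)-3-hydroxy-5-[(3E)-5-methoxy-3-methyl-5-oxopent-3-en-1-yl]-1,4a-dimethyl-6-methylidenedecahydronaphthalene-1-carboxylic acid (not isolated) | C=C1CC[C@@H]2[C@](C)(C[C@@H](O)C[C@]2(C)C(=O)O)[C@H]1CC/C(C)=C/C(=O)OC | intermediate
28 | (1S,3R,4aR,5S,8aR)-5-[(3E)-4-carboxy-3-methylbut-3-en-1-yl]-3-hydroxy-1,4a-dimethyl-6-methylidenedecahydronaphthalene-1-carboxylic acid (hypoxyterpoid A) | C=C1CC[C@@H]2[C@](C)(C[C@@H](O)C[C@]2(C)C(=O)O)[C@H]1CC/C(C)=C/C(=O)O | target

**Summary**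

Total step count: 12. Longest linear sequence: 12 steps (from 1).

Steps most likely to fail:

Step 5. The trivalent samarium enolate may be protonated, or consumed by aldol or Claisen pathways, before it is C-methylated, and the C9 ketone may be reduced in competition. The fallback uses known chemistry, sets out from 10 and returns at 23. The cyclisation is run under the classical protic conditions (SmI2, t-BuOH, THF, −78 °C), which should give 2-(trimethylsilyl)ethyl (3S,4aS,8aS)-3-hydroxy-4a-methyl-5-oxodecahydronaphthalene-1-carboxylate F1 as a mixture of C1 epimers (hydrogen in place of the C4 methyl). Silylation (TBSCl, imidazole) gives 2-(trimethylsilyl)ethyl (3S,4aS,8aS)-3-[(tert-butyldimethylsilyl)oxy]-4a-methyl-5-oxodecahydronaphthalene-1-carboxylate F2. One equivalent of lithium diisopropylamide enolises only the ketone, and the same Mannich methylenation gives 2-(trimethylsilyl)ethyl (3S,4aS,8aS)-3-[(tert-butyldimethylsilyl)oxy]-4a-methyl-6-methylidene-5-oxodecahydronaphthalene-1-carboxylate F3. Addition of organocerium reagent 20 and ClCO2Me gives 2-(trimethylsilyl)ethyl (3S,4aS,5S,8aS)-3-[(tert-butyldimethylsilyl)oxy]-5-[(methoxycarbonyl)oxy]-4a-methyl-6-methylidene-5-[4-(trimethylsilyl)but-3-yn-1-yl]decahydronaphthalene-1-carboxylate F4. Reduction with Pd(OAc)2, PBu3 and HCO2NH4 gives 2-(trimethylsilyl)ethyl (3S,4aS,5S,8aS)-3-[(tert-butyldimethylsilyl)oxy]-4a-methyl-6-methylidene-5-[4-(trimethylsilyl)but-3-yn-1-yl]decahydronaphthalene-1-carboxylate F5. Only then is the ester enolised (lithium diisopropylamide, THF, −78 °C) and methylated with MeI from the α face, which rejoins the route at 23.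

Step 1. C-allylation of the hindered magnesium enolate may lag behind proton transfer or O-allylation, and the salts that build up in a one-flask process may erode the enantioselectivity of the conjugate addition. The fallback sets out from 1 and returns at 5. The conjugate addition is run alone, and the magnesium enolate is silylated (Me3SiCl, Et3N) so that trimethyl{[(3S)-2-methyl-3-(prop-1-en-2-yl)cyclohex-1-en-1-yl]oxy}silane F6 can be isolated and its enantiomeric purity checked. MeLi in THF then liberates the lithium enolate regiospecifically, and allylation with 3 in the presence of DMPU gives 5.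

Step 9. Hydride transfer to the primary allyl terminus, or β-hydride elimination, would move the alkene into ring B or give dienes. The fallback sets out from 17 and returns at 23. Reagent 20 is added as in step 8 but the alkoxide is protonated, giving 2-(trimethylsilyl)ethyl (1S,3R,4aS,5S,8aR)-3-[(tert-butyldimethylsilyl)oxy]-5-hydroxy-1,4a-dimethyl-6-methylidene-5-[4-(trimethylsilyl)but-3-yn-1-yl]decahydronaphthalene-1-carboxylate F7. A 1,3-transposition catalysed by Ph3SiOReO3 moves the hydroxyl to C17 and gives 2-(trimethylsilyl)ethyl (1S,3R,4aS,8aR)-3-[(tert-butyldimethylsilyl)oxy]-6-(hydroxymethyl)-1,4a-dimethyl-5-[4-(trimethylsilyl)but-3-yn-1-yl]-1,2,3,4,4a,7,8,8a-octahydronaphthalene-1-carboxylate F8. Mitsunobu reaction with 2-nitrobenzenesulfonylhydrazide (PPh3, diethyl azodicarboxylate, −30 °C) gives 2-(trimethylsilyl)ethyl (1S,3R,4aS,8aR)-3-[(tert-butyldimethylsilyl)oxy]-1,4a-dimethyl-6-{[1-(2-nitrobenzenesulfonyl)hydrazinyl]methyl}-5-[4-(trimethylsilyl)but-3-yn-1-yl]-1,2,3,4,4a,7,8,8a-octahydronaphthalene-1-carboxylate F9. On warming, F9 loses the sulfinic acid to an allylic diazene, whose sigmatropic loss of nitrogen places hydrogen on C9 from the less hindered α face and the alkene at C8=C17, giving 23.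

Further compounds
F1 | step 5 | 2-(trimethylsilyl)ethyl (3S,4aS,8aS)-3-hydroxy-4a-methyl-5-oxodecahydronaphthalene-1-carboxylate (C1 epimers) | O=C1CCC[C@@H]2[C@]1(C)C[C@@H](O)CC2C(=O)OCC[Si](C)(C)C
F2 | step 5 | 2-(trimethylsilyl)ethyl (3S,4aS,8aS)-3-[(tert-butyldimethylsilyl)oxy]-4a-methyl-5-oxodecahydronaphthalene-1-carboxylate (C1 epimers) | O=C1CCC[C@@H]2[C@]1(C)C[C@@H](O[Si](C)(C)C(C)(C)C)CC2C(=O)OCC[Si](C)(C)C
F3 | step 5 | 2-(trimethylsilyl)ethyl (3S,4aS,8aS)-3-[(tert-butyldimethylsilyl)oxy]-4a-methyl-6-methylidene-5-oxodecahydronaphthalene-1-carboxylate (C1 epimers) | C=C1CC[C@@H]2[C@](C)(C[C@@H](O[Si](C)(C)C(C)(C)C)CC2C(=O)OCC[Si](C)(C)C)C1=O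
F4 | step 5 | 2-(trimethylsilyl)ethyl (3S,4aS,5S,8aS)-3-[(tert-butyldimethylsilyl)oxy]-5-[(methoxycarbonyl)oxy]-4a-methyl-6-methylidene-5-[4-(trimethylsilyl)but-3-yn-1-yl]decahydronaphthalene-1-carboxylate (C1 epimers) | C=C1CC[C@@H]2[C@](C)(C[C@@H](O[Si](C)(C)C(C)(C)C)CC2C(=O)OCC[Si](C)(C)C)[C@]1(OC(=O)OC)CCC#C[Si](C)(C)C
F5 | step 5 | 2-(trimethylsilyl)ethyl (3S,4aS,5S,8aS)-3-[(tert-butyldimethylsilyl)oxy]-4a-methyl-6-methylidene-5-[4-(trimethylsilyl)but-3-yn-1-yl]decahydronaphthalene-1-carboxylate (C1 epimers) | C=C1CC[C@@H]2[C@](C)(C[C@@H](O[Si](C)(C)C(C)(C)C)CC2C(=O)OCC[Si](C)(C)C)[C@H]1CCC#C[Si](C)(C)C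
F6 | step 1 | trimethyl{[(3S)-2-methyl-3-(prop-1-en-2-yl)cyclohex-1-en-1-yl]oxy}silane | CC1=C(O[Si](C)(C)C)CCC[C@H]1C(C)=C
F7 | step 9 | 2-(trimethylsilyl)ethyl (1S,3R,4aS,5S,8aR)-3-[(tert-butyldimethylsilyl)oxy]-5-hydroxy-1,4a-dimethyl-6-methylidene-5-[4-(trimethylsilyl)but-3-yn-1-yl]decahydronaphthalene-1-carboxylate | C=C1CC[C@@H]2[C@](C)(C[C@@H](O[Si](C)(C)C(C)(C)C)C[C@]2(C)C(=O)OCC[Si](C)(C)C)[C@]1(O)CCC#C[Si](C)(C)C
F8 | step 9 | 2-(trimethylsilyl)ethyl (1S,3R,4aS,8aR)-3-[(tert-butyldimethylsilyl)oxy]-6-(hydroxymethyl)-1,4a-dimethyl-5-[4-(trimethylsilyl)but-3-yn-1-yl]-1,2,3,4,4a,7,8,8a-octahydronaphthalene-1-carboxylate | OCC1=C(CCC#C[Si](C)(C)C)[C@@]2(C)C[C@@H](O[Si](C)(C)C(C)(C)C)C[C@](C)(C(=O)OCC[Si](C)(C)C)[C@@H]2CC1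
F9 | step 9 | 2-(trimethylsilyl)ethyl (1S,3R,4aS,8aR)-3-[(tert-butyldimethylsilyl)oxy]-1,4a-dimethyl-6-{[1-(2-nitrobenzenesulfonyl)hydrazinyl]methyl}-5-[4-(trimethylsilyl)but-3-yn-1-yl]-1,2,3,4,4a,7,8,8a-octahydronaphthalene-1-carboxylate | NN(CC1=C(CCC#C[Si](C)(C)C)[C@@]2(C)C[C@@H](O[Si](C)(C)C(C)(C)C)C[C@](C)(C(=O)OCC[Si](C)(C)C)[C@@H]2CC1)S(=O)(=O)c3ccccc3[N+](=O)[O-]
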